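The unsymmetrical 6,8'-biaryl is traced back to the twofold-symmetric 8,8'-dimer of genistein, which needs only the homocoupling of one iodinated monomer. The key step exploits the fact that in ring A both O1 and the C5 hydroxyl oxygen lie ortho to the acyl-bearing C4a: acid opens one pyranone (ring C) at O1–C2, the phloroglucinol ring turns about C4–C4a and the former 5-OH closes onto C2, so that the biaryl carbon C8 of that half becomes C6. One operation thus forms one O–C2 bond, closes one ring and breaks the symmetry. The precursor is free 8,8'-bigenistein, made from genistein by permethylation, C8 iodination, Ullmann coupling and demethylation.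

Key step: step 5

Assumption: the target SMILES defines no configuration at the hindered 6–8' biaryl axis, so the racemic atropisomer mixture is taken as the target and no stereo-element has to be controlled.

Numbering used: chromen-4-one positions O1, C2–C4, C4a, C5–C8, C8a; ring A is the benzo ring, ring B the 3-aryl ring, ring C the pyranone; primes mark the second isoflavone unit.

Step 1
Reactants: 1 genistein; 2 dimethyl sulfate
Product: 3 5,7,4'-tri-O-methylgenistein (5,7-dimethoxy-3-(4-methoxyphenyl)-4H-chromen-4-one)
Conditions: Me2SO4 (5 equiv), K2CO3 (6 equiv), acetone, reflux, 24–48 h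
Reagents that add atoms: dimethyl sulfate, COS(=O)(=O)OC
Why: Williamson-type O-methylation of the three phenoxides (SN2 at methyl) is standard for flavonoids; the chelated 5-OH reacts last, which is why excess reagent and prolonged reflux are planned.

Step 2
Reactants: 3 5,7,4'-tri-O-methylgenistein; 4 N-iodosuccinimide
Product: 5 8-iodo-5,7-dimethoxy-3-(4-methoxyphenyl)-4H-chromen-4-one
Conditions: NIS (1.05 equiv), TFA (0.3 equiv), MeCN, 0 °C to rt, dark
Reagents that add atoms: N-iodosuccinimide, O=C1CCC(=O)N1I
Why: Electrophilic aromatic iodination (SEAr) by acid-activated NIS should go to C8 of ring A, which is activated by O1 and the 7-OMe (both ortho) and by the 5-OMe (para) and is less shielded than C6, towards which the peri carbonyl pushes the methyl of the 5-OMe; ring B is a plain anisole and much less nucleophilic, and one equivalent of NIS limits double iodination.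

Step 3
Reactants: 5 8-iodo-5,7-dimethoxy-3-(4-methoxyphenyl)-4H-chromen-4-one (two molecules)
Product: 6 hexa-O-methyl-8,8'-bigenistein (8,8'-bi[5,7-dimethoxy-3-(4-methoxyphenyl)-4H-chromen-4-one])
Conditions: activated Cu powder (excess), DMF, 150 °C, Ar
Reagents that add atoms: none
Why: Ullmann reductive homocoupling of an aryl iodide through arylcopper intermediates tolerates the ether and chromone functions and has precedent for 8-iodo-5,7-dialkoxyflavones despite the two ortho oxygen substituents; the tetra-ortho-substituted biaryl should form as a racemic axis.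

Step 4
Reactants: 6 hexa-O-methyl-8,8'-bigenistein
Product: 7 8,8'-bigenistein (8,8'-bi[5,7-dihydroxy-3-(4-hydroxyphenyl)-4H-chromen-4-one])
Conditions: BBr3 (12 equiv), CH2Cl2, −78 °C to rt; then H2O, 0 °C
Reagents that add atoms: none
Why: Exhaustive BBr3 ether cleavage (Lewis acid complexation, bromide SN2 at methyl, hydrolysis of the aryl borates on quench) should free all six phenols, the chelated 5-OMe groups going first; under these anhydrous conditions water cannot open the pyranones, so symmetric 7 should reach the key step free of ring A isomers.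

Step 5
Reactants: 7 8,8'-bigenistein
Product: 9 6,8'-bigenistein (target; 5,7-dihydroxy-6-[5,7-dihydroxy-3-(4-hydroxyphenyl)-4-oxo-4H-chromen-8-yl]-3-(4-hydroxyphenyl)-4H-chromen-4-one), via ring-opened formyl ketone 8 (not isolated)
Conditions: 57% aq. HI, AcOH, 110 °C, Ar; HPLC control, quench (aq. Na2S2O3) near half turnover of the ring A units; Sephadex LH-20 (MeOH), then C18 HPLC; recovered symmetric dimers resubmitted
Reagents that add atoms: none
Why: Protonation of the C4 carbonyl of one half gives a 4-hydroxybenzopyrylium ion, water adds at C2 and the O1–C2 bond breaks to give the formyl ketone 8, whose acyl group on C4a is flanked by two free phenols (the former O1–H and the 5-OH); after a half turn about C4–C4a the former 5-OH adds to the protonated formyl carbon and loss of water restores the pyranone, now fused the other way round. This is the Wessely–Moser rearrangement, an established acid-mediated equilibration of 5-hydroxy-8-C-substituted flavones and isoflavones, 8-C-glycosides and 8-linked biflavones included, with their 6-substituted isomers. The one ring formed is closed by 6-exo-trig attack of the phenolic oxygen on the formyl C=O (equivalently a 6-endo-trig oxa-Michael closure on the enol tautomer), followed by dehydration, which makes the new O–C2 bond. No stereocentre arises, and the hindered biaryl axis is obtained as the racemate. The selectivity needed is one isomerization per molecule: because the two halves of 7 are homotopic the first event gives a single constitutional isomer whichever half reacts, but nothing in the substrate prevents the second, so with independent halves the mixed dimer should be at its statistical maximum when about half of all ring A units have turned, and the reaction is quenched there under HPLC control. Unchanged 7 and doubly rearranged material are separated and returned to the same conditions, since all three dimers belong to one equilibrium; the free phenols and the biaryl bond should be inert to hot HI, whose reducing character also suppresses oxidative side reactions.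

Compound list
1 | genistein (5,7-dihydroxy-3-(4-hydroxyphenyl)-4H-chromen-4-one) | O=c1c(-c2ccc(O)cc2)coc2cc(O)cc(O)c12 | starting material
2 | dimethyl sulfate | COS(=O)(=O)OC | starting material
3 | 5,7,4'-tri-O-methylgenistein (5,7-dimethoxy-3-(4-methoxyphenyl)-4H-chromen-4-one) | COc1ccc(cc1)-c1coc2cc(OC)cc(OC)c2c1=O | intermediate
4 | N-iodosuccinimide | O=C1CCC(=O)N1I | starting material
5 | 8-iodo-5,7-dimethoxy-3-(4-methoxyphenyl)-4H-chromen-4-one | COc1ccc(cc1)-c1coc2c(I)c(OC)cc(OC)c2c1=O | intermediate
6 | hexa-O-methyl-8,8'-bigenistein (8,8'-bi[5,7-dimethoxy-3-(4-methoxyphenyl)-4H-chromen-4-one], racemic axis) | COc1ccc(cc1)-c1coc2c(-c3c(OC)cc(OC)c4c(=O)c(-c5ccc(OC)cc5)coc34)c(OC)cc(OC)c2c1=O | intermediate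
7 | 8,8'-bigenistein (8,8'-bi[5,7-dihydroxy-3-(4-hydroxyphenyl)-4H-chromen-4-one], racemic axis) | O=c1c(-c2ccc(O)cc2)coc2c(-c3c(O)cc(O)c4c(=O)c(-c5ccc(O)cc5)coc34)c(O)cc(O)c12 | intermediate
8 | ring-opened formyl ketone, 2-(4-hydroxyphenyl)-3-oxo-3-{2,4,6-trihydroxy-3-[5,7-dihydroxy-3-(4-hydroxyphenyl)-4-oxo-4H-chromen-8-yl]phenyl}propanal (labile alpha-CH drawn without configuration, in equilibrium with its enol) | O=CC(c1ccc(O)cc1)C(=O)c1c(O)cc(O)c(-c2c(O)cc(O)c3c(=O)c(-c4ccc(O)cc4)coc23)c1O | intermediate (not isolated)
9 | 6,8'-bigenistein (5,7-dihydroxy-6-[5,7-dihydroxy-3-(4-hydroxyphenyl)-4-oxo-4H-chromen-8-yl]-3-(4-hydroxyphenyl)-4H-chromen-4-one, racemic axis) | O=c1c(-c2ccc(O)cc2)coc2cc(O)c(-c3c(O)cc(O)c4c(=O)c(-c5ccc(O)cc5)coc34)c(O)c12 | target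

Total step count: 5
Longest linear sequence: 5 steps (1 → 3 → 5 → 6 → 7 → 9)

Steps most likely to fail

1. Step 5. What may go wrong:
- both halves turn before the reaction can be stopped, or the equilibrium leaves the mixed dimer minor;
- the ring-opened form loses its formyl carbon as formic acid;
- the three isomeric hexaphenols resist chromatographic separation.

Fallback: the symmetry is broken at the C–C bond-forming stage by a Suzuki–Miyaura cross-coupling of a 6-iodo monomer with an 8-boryl monomer. It sets out from 3 and 5 and rejoins the route at 9. The chelated 5-OMe of 3 is cleaved selectively (BCl3, CH2Cl2, 0 °C) to give 5-hydroxy-7-methoxy-3-(4-methoxyphenyl)-4H-chromen-4-one F1. NIS in DMF at rt then iodinates ortho to the free chelated phenol to give 5-hydroxy-6-iodo-7-methoxy-3-(4-methoxyphenyl)-4H-chromen-4-one F2. In parallel, Miyaura borylation of 5 (B2pin2, Pd(dppf)Cl2, KOAc, dioxane, 90 °C) gives 5,7-dimethoxy-3-(4-methoxyphenyl)-8-(4,4,5,5-tetramethyl-1,3,2-dioxaborolan-2-yl)-4H-chromen-4-one F3. F2 and F3 are joined (Pd(OAc)2, SPhos, K3PO4, toluene, 100 °C) to the 6,8'-linked penta-O-methyl ether, 5-hydroxy-7-methoxy-3-(4-methoxyphenyl)-6-[5,7-dimethoxy-3-(4-methoxyphenyl)-4-oxo-4H-chromen-8-yl]-4H-chromen-4-one F4. BBr3 in CH2Cl2 removes the five methyl groups to give 9.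

2. Step 3. What may go wrong: slow coupling at the doubly ortho-oxygenated carbon, with reductive loss of iodine competing.

Fallback: the homocoupling is replaced by a Negishi cross-coupling. It sets out from 5 and rejoins the route at 6. One portion of 5 is converted by LiCl-assisted zinc insertion (Zn dust, LiCl, THF, 50 °C) into [5,7-dimethoxy-3-(4-methoxyphenyl)-4-oxo-4H-chromen-8-yl]zinc iodide F5, which is used in solution. It is coupled with a second portion of 5 (Pd2(dba)3, SPhos, THF/NMP, 70 °C), conditions suited to tetra-ortho-substituted biaryls, to give 6.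

3. Step 2. What may go wrong: attack at C6 or on ring B, or double iodination, giving mixtures that are hard to separate. The site would be checked by NOE: the remaining ring A proton of 5 should contact both methoxy groups. Attack at C6 would not be fatal in principle, since 6-linked and 8-linked units interconvert in step 5, but a single defined iodide is wanted for a clean coupling.

Fallback: the iodine is placed on the ring-opened ketone, where a free phenol directs it, and the pyranone is then rebuilt. It sets out from 3 and rejoins the route at 5. Alkaline ring opening of 3 (KOH, aq. EtOH, reflux), with the C2 carbon leaving as formate, gives the deoxybenzoin 1-(2-hydroxy-4,6-dimethoxyphenyl)-2-(4-methoxyphenyl)ethan-1-one F6. NIS (MeCN, rt) should iodinate ortho to the free chelated hydroxyl to give 1-(2-hydroxy-3-iodo-4,6-dimethoxyphenyl)-2-(4-methoxyphenyl)ethan-1-one F7; its site can be confirmed at this stage, since the remaining ring proton should show NOE contacts to two methoxy groups. Condensation with N,N-dimethylformamide dimethyl acetal (toluene, 100 °C) closes the pyranone through the enaminone and gives 5, with the iodine next to the oxygen that becomes O1.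

Further compounds
F1 | step 5 | 5-hydroxy-7-methoxy-3-(4-methoxyphenyl)-4H-chromen-4-one | COc1ccc(cc1)-c1coc2cc(OC)cc(O)c2c1=O
F2 | step 5 | 5-hydroxy-6-iodo-7-methoxy-3-(4-methoxyphenyl)-4H-chromen-4-one | COc1ccc(cc1)-c1coc2cc(OC)c(I)c(O)c2c1=O
F3 | step 5 | 5,7-dimethoxy-3-(4-methoxyphenyl)-8-(4,4,5,5-tetramethyl-1,3,2-dioxaborolan-2-yl)-4H-chromen-4-one | COc1ccc(cc1)-c1coc2c(B3OC(C)(C)C(C)(C)O3)c(OC)cc(OC)c2c1=O
F4 | step 5 | 5-hydroxy-7-methoxy-3-(4-methoxyphenyl)-6-[5,7-dimethoxy-3-(4-methoxyphenyl)-4-oxo-4H-chromen-8-yl]-4H-chromen-4-one | COc1ccc(cc1)-c1coc2cc(OC)c(-c3c(OC)cc(OC)c4c(=O)c(-c5ccc(OC)cc5)coc34)c(O)c2c1=O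
F5 | step 3 | [5,7-dimethoxy-3-(4-methoxyphenyl)-4-oxo-4H-chromen-8-yl]zinc iodide | COc1ccc(cc1)-c1coc2c([Zn]I)c(OC)cc(OC)c2c1=O
F6 | step 2 | 1-(2-hydroxy-4,6-dimethoxyphenyl)-2-(4-methoxyphenyl)ethan-1-one | COc1ccc(CC(=O)c2c(O)cc(OC)cc2OC)cc1
F7 | step 2 | 1-(2-hydroxy-3-iodo-4,6-dimethoxyphenyl)-2-(4-methoxyphenyl)ethan-1-one | COc1ccc(CC(=O)c2c(O)c(I)c(OC)cc2OC)cc1
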